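**Retrosynthetic overview**
1. Target ⇒ (desilylation) ⇒ C8–O ester bond. This is the key step: a Mitsunobu C–O bond formation with inversion at C8 between the macrocyclic 8-epi alcohol and the silyl-protected side-chain acid.
2. Ten-membered carbocycle ⇒ C1=C10 by ring-closing metathesis of an open-chain hydroxy triene.
3. Triene ⇒ C7–C8 by zinc Barbier coupling of a (5R)-3-(bromomethyl)butenolide with an (S)-α-acetoxy aldehyde (C9–O fixed by lipase O-acetylation of a Baylis–Hillman adduct).
4. Butenolide ⇒ new CO2-based carboxylative lactonisation (C11–C12 bond and the lactone C–O bond) of an (R)-propargylic alcohol made from an enal and a propargyl silyl ether.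
5. Ring order: γ-lactone first (step 4), cyclodecadiene second (step 12).

Assumption: germacrane numbering (C1–C15) is used for atom locants in the explanations, and simple reagents are given by name and SMILES without a compound number.

Step 1
Reactants: 1 hex-1-en-5-yne
Product: 4 (2E)-3-methylhepta-2,6-dien-1-ol, via alkenylalane 2 (not isolated), via lithium aluminate 3 (not isolated)
Conditions: Me3Al (2 equiv), Cp2ZrCl2 (20 mol%), CH2Cl2, 0 °C to rt; n-BuLi, THF, −78 °C; (CH2O)n, −78 °C to rt; aq. HCl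
Reagents that add atoms: trimethylaluminium (C[Al](C)C); paraformaldehyde as formaldehyde (C=O)
Why: Negishi zirconium-catalysed carboalumination adds Me and Al syn across the terminal alkyne only (the alkene is inert), and the derived aluminate is hydroxymethylated with retention, which fixes the (E)-trisubstituted C4=C5 alkene.

Step 2
Reactants: 4 (2E)-3-methylhepta-2,6-dien-1-ol
Product: 5 (2E)-3-methylhepta-2,6-dienal
Conditions: Cu(MeCN)4OTf (5 mol%), 2,2'-bipyridine, TEMPO, N-methylimidazole, air, MeCN, rt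
Reagents that add atoms: none
Why: Stahl copper/TEMPO aerobic oxidation of a primary allylic alcohol stops at the enal and does not isomerise the alkene.

Step 3
Reactants: 5 (2E)-3-methylhepta-2,6-dienal; 6 tert-butyl(dimethyl)(prop-2-yn-1-yloxy)silane
Product: 8 (4R,5E)-1-[(tert-butyldimethylsilyl)oxy]-6-methyldeca-5,9-dien-2-yn-4-ol, via alkynylzinc 7 (not isolated)
Conditions: (S,S)-ProPhenol (20 mol%), Me2Zn (3 equiv), Ph3PO (40 mol%), toluene, 4 °C; aq. NH4Cl
Reagents that add atoms: none
Why: Trost ProPhenol–zinc alkynylation delivers the zinc acetylide to one enantiotopic face of the enal carbonyl and sets the carbinol centre (future C6) as R (ligand enantiomer selected for this sense).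

Step 4
Reactants: 8 (4R,5E)-1-[(tert-butyldimethylsilyl)oxy]-6-methyldeca-5,9-dien-2-yn-4-ol
Product: 11 (5R)-3-{[(tert-butyldimethylsilyl)oxy]methyl}-5-[(1E)-2-methylhexa-1,5-dien-1-yl]furan-2(5H)-one, via oxa-aluminacycle 9 (not isolated), via hydroxy acid 10 (not isolated)
Conditions: NaAlH2(OCH2CH2OCH3)2 (1.1 equiv), THF, 0 °C to rt; (IPr)CuCl [IPr = 1,3-bis(2,6-diisopropylphenyl)imidazol-2-ylidene] (5 mol%), CO2 (1 atm), 0 °C to rt; 1 M HCl, 0 °C
Reagents that add atoms: carbon dioxide (O=C=O)
Why: Proposed new method: hydroxyl-directed trans-hydroalumination puts H on C7 and Al on C11 through a five-membered oxa-aluminacycle, the alkenyl–Al bond is passed to the copper–carbene catalyst and inserts CO2 with retention of alkene geometry, so the new carboxyl group sits cis to the C6 oxygen and closes the lactone C–O bond on acidification without touching the stereocentre; the closest known reactions are the copper–carbene-catalysed carboxylation of alkenylaluminium reagents made by syn-hydro- or carbo-alumination, and the two-pot trans-hydroalumination/iodination then palladium-catalysed carbonylative lactonisation.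

Step 5
Reactants: 11 (5R)-3-{[(tert-butyldimethylsilyl)oxy]methyl}-5-[(1E)-2-methylhexa-1,5-dien-1-yl]furan-2(5H)-one
Product: 12 (5R)-3-(bromomethyl)-5-[(1E)-2-methylhexa-1,5-dien-1-yl]furan-2(5H)-one
Conditions: Ph3PBr2 (1.2 equiv), CH2Cl2, 0 °C to rt
Reagents that add atoms: dibromotriphenylphosphorane (BrP(Br)(c1ccccc1)(c1ccccc1)c1ccccc1)
Why: Appel-type direct conversion of a primary silyl ether into the bromide via a silyloxyphosphonium ion, under neutral conditions that leave the acidic C6–H and the alkenes alone.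

Step 6
Reactants: 13 acrolein; 14 methyl acrylate
Product: 15 methyl 3-hydroxy-2-methylenepent-4-enoate (racemic)
Conditions: DABCO (15 mol%), neat, 0 °C to rt
Reagents that add atoms: none
Why: Morita–Baylis–Hillman reaction, in which the DABCO-derived acrylate enolate adds 1,2 to the aldehyde and the amine is then eliminated.

Step 7
Reactants: 15 methyl 3-hydroxy-2-methylenepent-4-enoate (racemic)
Product: 16 methyl (3R)-3-acetoxy-2-methylenepent-4-enoate
Conditions: lipase PS (Burkholderia cepacia, immobilised), vinyl acetate (3 equiv), MTBE, 30 °C, stopped near 50% conversion; (S)-alcohol separated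
Reagents that add atoms: vinyl acetate (C=COC(C)=O)
Why: Lipase kinetic resolution by transesterification, where the Kazlauskas rule (vinyl = medium, 1-(methoxycarbonyl)vinyl = large) predicts acetylation of the (R)-alcohol, so the C9 acetate is installed with the configuration of the target.

Step 8
Reactants: 16 methyl (3R)-3-acetoxy-2-methylenepent-4-enoate
Product: 18 methyl (3S)-3-acetoxy-2-methylene-4-oxobutanoate, via ozonide 17 (not isolated)
Conditions: O3 (1.0 equiv, Sudan Red 7B end point), CH2Cl2, −78 °C; PPh3, −78 °C to 0 °C; used at once without chromatography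
Reagents that add atoms: ozone ([O-][O+]=O)
Why: Ozonolysis cleaves the monosubstituted alkene much faster than the electron-poor acrylate, and the neutral reductive work-up gives the α-acetoxy aldehyde without touching the stereocentre (the descriptor changes from R to S only through priorities).

Step 9
Reactants: 19 ethyl 2-(hydroxymethyl)prop-2-enoate
Product: 20 ethyl 2-{[(tert-butyldimethylsilyl)oxy]methyl}prop-2-enoate
Conditions: TBSCl, imidazole, CH2Cl2, 0 °C to rt
Reagents that add atoms: tert-butyl(chloro)dimethylsilane (C[Si](C)(Cl)C(C)(C)C)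
Why: Standard imidazole-promoted silylation of a primary alcohol.

Step 10
Reactants: 20 ethyl 2-{[(tert-butyldimethylsilyl)oxy]methyl}prop-2-enoate
Product: 21 2-{[(tert-butyldimethylsilyl)oxy]methyl}prop-2-enoic acid
Conditions: LiOH, THF/H2O, 0 °C; 1 M HCl to pH 3
Reagents that add atoms: water (O)
Why: Saponification of the ethyl ester at 0 °C, which the primary silyl ether survives.

Step 11
Reactants: 12 (5R)-3-(bromomethyl)-5-[(1E)-2-methylhexa-1,5-dien-1-yl]furan-2(5H)-one; 18 methyl (3S)-3-acetoxy-2-methylene-4-oxobutanoate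
Product: 23 methyl (3S,4R)-3-acetoxy-4-hydroxy-2-methylene-4-{(2R,3R)-4-methylene-2-[(1E)-2-methylhexa-1,5-dien-1-yl]-5-oxotetrahydrofuran-3-yl}butanoate, via allylzinc bromide 22 (not isolated)
Conditions: Zn dust (3 equiv), THF/sat. aq. NH4Cl (2:1), 0 °C
Reagents that add atoms: none
Why: Zinc Barbier 2-(alkoxycarbonyl)allylation, in which the allylzinc attacks through C7 anti to the C6 dienyl group (6,7-trans lactone) via a closed chair transition state (7,8-anti), a sense that coincides with polar Felkin–Anh attack on the (S)-α-acetoxy aldehyde and gives the (8R) alcohol with the exocyclic methylene regenerated.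

Step 12
Reactants: 23 methyl (3S,4R)-3-acetoxy-4-hydroxy-2-methylene-4-{(2R,3R)-4-methylene-2-[(1E)-2-methylhexa-1,5-dien-1-yl]-5-oxotetrahydrofuran-3-yl}butanoate
Product: 24 methyl (3aR,4R,5S,6E,10E,11aR)-5-acetoxy-4-hydroxy-10-methyl-3-methylene-2-oxo-2,3,3a,4,5,8,9,11a-octahydrocyclodeca[b]furan-6-carboxylate
Conditions: second-generation Hoveyda–Grubbs catalyst (15 mol%), 1,2-dichloroethane (0.5 mM), 60 °C
Reagents that add atoms: none
Why: Ring-closing metathesis between the terminal vinyl group and the 2-substituted acrylate releases ethene and gives the trisubstituted enoate with C2 trans to the ester (C2 and C9 cis on the ring), the geometry favoured both by the ten-membered ring and by the enoate.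

Step 13
Reactants: 24 methyl (3aR,4R,5S,6E,10E,11aR)-5-acetoxy-4-hydroxy-10-methyl-3-methylene-2-oxo-2,3,3a,4,5,8,9,11a-octahydrocyclodeca[b]furan-6-carboxylate; 21 2-{[(tert-butyldimethylsilyl)oxy]methyl}prop-2-enoic acid
Product: 25 methyl (3aS,4S,5S,6E,10E,11aR)-5-acetoxy-4-[(2-{[(tert-butyldimethylsilyl)oxy]methyl}prop-2-enoyl)oxy]-10-methyl-3-methylene-2-oxo-2,3,3a,4,5,8,9,11a-octahydrocyclodeca[b]furan-6-carboxylate
Conditions: PPh3, DIAD (betaine preformed), toluene, 0 °C to rt
Reagents that add atoms: none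
Why: Mitsunobu esterification, in which the carboxylate of 21 displaces the C8 oxyphosphonium group by SN2 with inversion, so one C–O bond formation corrects C8 from R to S (8β) and attaches the side chain.

Step 14
Reactants: 25 methyl (3aS,4S,5S,6E,10E,11aR)-5-acetoxy-4-[(2-{[(tert-butyldimethylsilyl)oxy]methyl}prop-2-enoyl)oxy]-10-methyl-3-methylene-2-oxo-2,3,3a,4,5,8,9,11a-octahydrocyclodeca[b]furan-6-carboxylate
Product: 26 methyl (3aS,4S,5S,6E,10E,11aR)-5-acetoxy-4-{[2-(hydroxymethyl)prop-2-enoyl]oxy}-10-methyl-3-methylene-2-oxo-2,3,3a,4,5,8,9,11a-octahydrocyclodeca[b]furan-6-carboxylate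
Conditions: HF·pyridine, pyridine, THF, 0 °C
Reagents that add atoms: none
Why: Fluoride-mediated desilylation of the primary silyl ether under buffered, non-basic conditions that leave the esters, the lactone and the three Michael acceptors intact.

**Compound list**
1 | hex-1-en-5-yne | C=CCCC#C | starting material
2 | dimethyl[(1E)-2-methylhexa-1,5-dien-1-yl]alumane | C[Al](C)/C=C(\C)CCC=C | intermediate
3 | lithium butyl(dimethyl)[(1E)-2-methylhexa-1,5-dien-1-yl]aluminate | [Li+].CCCC[Al-](C)(C)/C=C(\C)CCC=C | intermediate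
4 | (2E)-3-methylhepta-2,6-dien-1-ol | OC/C=C(\C)CCC=C | intermediate
5 | (2E)-3-methylhepta-2,6-dienal | O=C/C=C(\C)CCC=C | intermediate
6 | tert-butyl(dimethyl)(prop-2-yn-1-yloxy)silane | C#CCO[Si](C)(C)C(C)(C)C | starting material
7 | methyl{3-[(tert-butyldimethylsilyl)oxy]prop-1-yn-1-yl}zinc | C[Zn]C#CCO[Si](C)(C)C(C)(C)C | intermediate
8 | (4R,5E)-1-[(tert-butyldimethylsilyl)oxy]-6-methyldeca-5,9-dien-2-yn-4-ol | O[C@H](/C=C(\C)CCC=C)C#CCO[Si](C)(C)C(C)(C)C | intermediate
9 | sodium (5R)-3-{[(tert-butyldimethylsilyl)oxy]methyl}-2,2-bis(2-methoxyethoxy)-5-[(1E)-2-methylhexa-1,5-dien-1-yl]-2,5-dihydro-1,2-oxaluminol-2-uide | [Na+].COCCO[Al-]1(OCCOC)O[C@H](/C=C(\C)CCC=C)C=C1CO[Si](C)(C)C(C)(C)C | intermediate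
10 | (2Z,4R,5E)-2-{[(tert-butyldimethylsilyl)oxy]methyl}-4-hydroxy-6-methyldeca-2,5,9-trienoic acid | O[C@H](/C=C(\C)CCC=C)/C=C(/CO[Si](C)(C)C(C)(C)C)C(=O)O | intermediate
11 | (5R)-3-{[(tert-butyldimethylsilyl)oxy]methyl}-5-[(1E)-2-methylhexa-1,5-dien-1-yl]furan-2(5H)-one | CC(C)(C)[Si](C)(C)OCC1=C[C@@H](/C=C(\C)CCC=C)OC1=O | intermediate
12 | (5R)-3-(bromomethyl)-5-[(1E)-2-methylhexa-1,5-dien-1-yl]furan-2(5H)-one | BrCC1=C[C@@H](/C=C(\C)CCC=C)OC1=O | intermediate
13 | acrolein (prop-2-enal) | C=CC=O | starting material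
14 | methyl acrylate | C=CC(=O)OC | starting material
15 | methyl 3-hydroxy-2-methylenepent-4-enoate (racemic) | C=CC(O)C(=C)C(=O)OC | intermediate
16 | methyl (3R)-3-acetoxy-2-methylenepent-4-enoate | C=C[C@@H](OC(C)=O)C(=C)C(=O)OC | intermediate
17 | methyl (3S)-3-acetoxy-2-methylene-3-(1,2,4-trioxolan-3-yl)propanoate (both epimers at the trioxolane carbon) | C1OC(OO1)[C@@H](OC(C)=O)C(=C)C(=O)OC | intermediate
18 | methyl (3S)-3-acetoxy-2-methylene-4-oxobutanoate | O=C[C@@H](OC(C)=O)C(=C)C(=O)OC | intermediate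
19 | ethyl 2-(hydroxymethyl)prop-2-enoate | C=C(CO)C(=O)OCC | starting material
20 | ethyl 2-{[(tert-butyldimethylsilyl)oxy]methyl}prop-2-enoate | C=C(CO[Si](C)(C)C(C)(C)C)C(=O)OCC | intermediate
21 | 2-{[(tert-butyldimethylsilyl)oxy]methyl}prop-2-enoic acid | C=C(CO[Si](C)(C)C(C)(C)C)C(=O)O | intermediate
22 | bromo({(5R)-5-[(1E)-2-methylhexa-1,5-dien-1-yl]-2-oxo-2,5-dihydrofuran-3-yl}methyl)zinc | Br[Zn]CC1=C[C@@H](/C=C(\C)CCC=C)OC1=O | intermediate
23 | methyl (3S,4R)-3-acetoxy-4-hydroxy-2-methylene-4-{(2R,3R)-4-methylene-2-[(1E)-2-methylhexa-1,5-dien-1-yl]-5-oxotetrahydrofuran-3-yl}butanoate | O[C@H]([C@H]1C(=C)C(=O)O[C@@H]1/C=C(\C)CCC=C)[C@@H](OC(C)=O)C(=C)C(=O)OC | intermediate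
24 | methyl (3aR,4R,5S,6E,10E,11aR)-5-acetoxy-4-hydroxy-10-methyl-3-methylene-2-oxo-2,3,3a,4,5,8,9,11a-octahydrocyclodeca[b]furan-6-carboxylate (8-epi alcohol) | O[C@@H]1[C@H]2C(=C)C(=O)O[C@@H]2/C=C(\C)CC/C=C(/C(=O)OC)[C@@H]1OC(C)=O | intermediate
25 | methyl (3aS,4S,5S,6E,10E,11aR)-5-acetoxy-4-[(2-{[(tert-butyldimethylsilyl)oxy]methyl}prop-2-enoyl)oxy]-10-methyl-3-methylene-2-oxo-2,3,3a,4,5,8,9,11a-octahydrocyclodeca[b]furan-6-carboxylate | C=C(CO[Si](C)(C)C(C)(C)C)C(=O)O[C@H]1[C@H]2C(=C)C(=O)O[C@@H]2/C=C(\C)CC/C=C(/C(=O)OC)[C@@H]1OC(C)=O | intermediate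
26 | methyl (3aS,4S,5S,6E,10E,11aR)-5-acetoxy-4-{[2-(hydroxymethyl)prop-2-enoyl]oxy}-10-methyl-3-methylene-2-oxo-2,3,3a,4,5,8,9,11a-octahydrocyclodeca[b]furan-6-carboxylate (CNP0291058.1; germacrane 6R,7S,8S,9S) | C=C(CO)C(=O)O[C@H]1[C@H]2C(=C)C(=O)O[C@@H]2/C=C(\C)CC/C=C(/C(=O)OC)[C@@H]1OC(C)=O | target

**Step count and risks**
Total steps: 14. Longest linear sequence: 9 steps (steps 1–5, then 11–14).

The three steps most likely to fail:

Step 4 (the proposed new carboxylative lactonisation). The alkoxy-rich aluminate may not pass its alkenyl group to copper, or may lose silanolate by β-elimination to an allene. The fallback uses known chemistry, sets out from 8 and comes back at 11. The same trans-hydroalumination with NaAlH2(OCH2CH2OCH3)2 is quenched with iodine at −78 °C to give the vinyl iodide (2Z,4R,5E)-1-[(tert-butyldimethylsilyl)oxy]-2-iodo-6-methyldeca-2,5,9-trien-4-ol F1. Carbonylative lactonisation of F1 with PdCl2(PPh3)2 (5 mol%), CO (1 atm) and Et3N in THF at 50 °C then closes the butenolide 11.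

Step 12 (ring-closing metathesis). A strained cyclodeca-1,5-diene has to be closed onto a hindered 2-substituted acrylate, so oligomers or no reaction are possible; the free 8-hydroxyl can also lactonise onto the C14 ester on prolonged heating. The fallback moves the ring closure to a carbonyl addition, sets out from 12 and 18 and comes back at 24. Cross-metathesis of the terminal alkene of 12 (in excess) with the acrylate of 18 (second-generation Hoveyda–Grubbs catalyst, CH2Cl2, 40 °C) forms C1=C10 first and gives methyl (2E,6E)-2-[(1S)-1-acetoxy-2-oxoethyl]-7-[(2R)-4-(bromomethyl)-5-oxo-2,5-dihydrofuran-2-yl]-6-methylhepta-2,6-dienoate F2. Zinc dust in THF/aqueous NH4Cl at high dilution (or CrCl2 in THF) then closes the ten-membered ring by intramolecular Barbier allylation at C7–C8 to 24; the stereochemical outcome of this macrocyclisation would have to be checked.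

Step 13 (Mitsunobu inversion). C8 is flanked by two branched carbons, the C9 acetate can act as a neighbouring group (retention or acyl shift), and E2 elimination toward C7 competes. The fallback replaces the SN2 step by a redox inversion, sets out from 24 and comes back at 25. Dess–Martin periodinane with NaHCO3 in CH2Cl2 at 0 °C gives the ketone methyl (3aS,5S,6E,10E,11aR)-5-acetoxy-10-methyl-3-methylene-2,4-dioxo-2,3,3a,4,5,8,9,11a-octahydrocyclodeca[b]furan-6-carboxylate F3. Luche reduction (NaBH4, CeCl3·7H2O, MeOH, −78 °C), with hydride expected anti to the C9 acetoxy group (polar Felkin–Anh), gives the 8β-alcohol methyl (3aR,4S,5S,6E,10E,11aR)-5-acetoxy-4-hydroxy-10-methyl-3-methylene-2-oxo-2,3,3a,4,5,8,9,11a-octahydrocyclodeca[b]furan-6-carboxylate F4. Steglich esterification of F4 with acid 21 (EDC·HCl, DMAP, CH2Cl2) then gives 25 with retention.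

**Further compounds**
F1 | step 4 | (2Z,4R,5E)-1-[(tert-butyldimethylsilyl)oxy]-2-iodo-6-methyldeca-2,5,9-trien-4-ol | O[C@H](/C=C(\C)CCC=C)/C=C(\I)CO[Si](C)(C)C(C)(C)C
F2 | step 12 | methyl (2E,6E)-2-[(1S)-1-acetoxy-2-oxoethyl]-7-[(2R)-4-(bromomethyl)-5-oxo-2,5-dihydrofuran-2-yl]-6-methylhepta-2,6-dienoate | BrCC1=C[C@@H](/C=C(\C)CC/C=C(/C(=O)OC)[C@H](OC(C)=O)C=O)OC1=O
F3 | step 13 | methyl (3aS,5S,6E,10E,11aR)-5-acetoxy-10-methyl-3-methylene-2,4-dioxo-2,3,3a,4,5,8,9,11a-octahydrocyclodeca[b]furan-6-carboxylate | O=C1[C@H]2C(=C)C(=O)O[C@@H]2/C=C(\C)CC/C=C(/C(=O)OC)[C@@H]1OC(C)=O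
F4 | step 13 | methyl (3aR,4S,5S,6E,10E,11aR)-5-acetoxy-4-hydroxy-10-methyl-3-methylene-2-oxo-2,3,3a,4,5,8,9,11a-octahydrocyclodeca[b]furan-6-carboxylate | O[C@H]1[C@H]2C(=C)C(=O)O[C@@H]2/C=C(\C)CC/C=C(/C(=O)OC)[C@@H]1OC(C)=O
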